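**Retrosynthetic overview**
1. Target 17 ⇐ one-pot lactone methanolysis and C-6 prenylation (prenyl bromide 15) of tricyclic lactone 14 ⇐ double O-demethylation of chromanone 13.
2. Chromanone ring (O1–C2 bond) ⇐ quinidine-catalysed oxa-Michael closure of o-hydroxyaryl tigloyl ketone 11 ⇐ phenol 9 + tigloyl chloride 10.
3. Phenol 9 ⇐ methanolysis of dihydrocoumarin 8 ⇐ Baeyer–Villiger ring expansion of indanone 7; this turns the resorcinol pattern into the phloroglucinol pattern and delivers the new oxygen as the only free phenol (the later O1).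
4. Indanone 7 ⇐ Friedel–Crafts ring closure of acid 6 ⇐ new enantioselective Friedel–Crafts conjugate addition of 1,3-dimethoxybenzene 2 (from resorcinol 1) to (E)-hex-2-enoic acid 3.
5. Ring order: arene (bought) → cyclopentanone → six-membered lactone by expansion (then opened) → pyranone → lactone re-closed in step 7 and opened for good in step 8.

Assumption: the facial sense of quinidine in step 6 is taken by analogy; if the first run shows the opposite sense, quinine is used instead. For step 2, the first run fixes which enantiomer of the IDPi delivers the (S) acid.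

**Route**

Step 1
Reactants: 1 resorcinol
Product: 2 1,3-dimethoxybenzene
Conditions: MeI (2.5 equiv), K2CO3, acetone, reflux
Reagents that add atoms: iodomethane, CI
Why: Williamson ether synthesis (double O-methylation) gives the acid- and peracid-stable dimethyl ether, and no stereocentre is formed.

Step 2
Reactants: 2 1,3-dimethoxybenzene; 3 (E)-hex-2-enoic acid
Product: 6 (S)-3-(2,4-dimethoxyphenyl)hexanoic acid, via trimethylsilyl (E)-hex-2-enoate 4 (not isolated), via trimethylsilyl (S)-3-(2,4-dimethoxyphenyl)hexanoate 5 (not isolated)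
Conditions: 3, CH2=CHCH2SiMe3 (1.3 equiv), IDPi (confined BINOL-derived N-triflyl imidodiphosphorimidate acid, 3 mol %, enantiomer chosen to give (S)-6), PhMe, rt; then 2 (3 equiv), −40 °C; 1 M HCl work-up
Reagents that add atoms: none
Why: Proposed new method: the chiral acid is silylated by the allylsilane to a silylium ion pair that O-silylates silyl ester 4 to a bis(silyloxy)allyl cation held in the confined chiral anion, C-4 of arene 2 (a π-nucleophile of about the strength of cyclopentadiene, which such cations already engage) adds to one face of the β-carbon and so sets the (S) benzylic centre, and proton loss from the Wheland intermediate followed by protodesilylation of the bis-silyl ketene acetal returns 5 and the silylium catalyst; the closest known reactions are silylium-based asymmetric counteranion-directed Diels–Alder and Mukaiyama–Michael additions to α,β-unsaturated esters and Brønsted-acid-catalysed Friedel–Crafts conjugate additions of indoles.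

Step 3
Reactants: 6 (S)-3-(2,4-dimethoxyphenyl)hexanoic acid
Product: 7 (S)-4,6-dimethoxy-3-propylindan-1-one
Conditions: P2O5 in CH3SO3H (1:10 w/w), 45 °C, high dilution
Reagents that add atoms: none
Why: Intramolecular Friedel–Crafts acylation through the mixed anhydride/acylium ion closes the five-membered ketone on the only free ortho carbon, and the C-3 stereocentre is not enolisable and stays (S).

Step 4
Reactants: 7 (S)-4,6-dimethoxy-3-propylindan-1-one
Product: 9 methyl (S)-3-(2-hydroxy-4,6-dimethoxyphenyl)hexanoate, via (S)-5,7-dimethoxy-4-propylchroman-2-one 8 (not isolated)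
Conditions: mCPBA (1.5 equiv), TsOH·H2O (5 mol %), CH2Cl2, 0 °C → rt; aq. Na2SO3/NaHCO3 wash, concentrate; then NaOMe (1.1 equiv), MeOH, 0 °C, 15 min; AcOH
Reagents that add atoms: mCPBA (3-chloroperoxybenzoic acid), OOC(=O)c1cccc(Cl)c1; sodium methoxide, [Na+].[O-]C
Why: Baeyer–Villiger oxidation, in which the aryl carbon of the Criegee adduct migrates in preference to the primary CH2 so that oxygen is inserted between C-1 and C-7a with ring expansion to dihydrocoumarin 8 (the remote stereocentre is untouched), followed by methoxide transesterification that opens the aryl lactone to the free phenol.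

Step 5
Reactants: 9 methyl (S)-3-(2-hydroxy-4,6-dimethoxyphenyl)hexanoate; 10 tigloyl chloride ((E)-2-methylbut-2-enoyl chloride)
Product: 11 methyl (S)-3-{2-hydroxy-4,6-dimethoxy-3-[(E)-2-methylbut-2-enoyl]phenyl}hexanoate
Conditions: TiCl4 (1.2 equiv), CH2Cl2, −20 → 0 °C (9 used crude, directly after step 4)
Reagents that add atoms: none
Why: Friedel–Crafts acylation directed ortho by the titanium phenoxide chelate gives the o-hydroxyaryl enone, no stereocentre is formed, and because the only free OH is the one delivered by the ring expansion the later ring closure has a single possible regiochemistry.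

Step 6
Reactants: 11 methyl (S)-3-{2-hydroxy-4,6-dimethoxy-3-[(E)-2-methylbut-2-enoyl]phenyl}hexanoate
Product: 13 methyl (S)-3-[(2S,3S)-5,7-dimethoxy-2,3-dimethyl-4-oxochroman-8-yl]hexanoate, via cis-(2S,3R)-chromanone 12 (not isolated)
Conditions: quinidine (20 mol %), PhCl, 15 °C, 72 h; then Et3N (0.5 equiv), MgI2 (0.2 equiv), CH2Cl2, rt
Reagents that add atoms: none
Why: Cinchona-alkaloid-catalysed intramolecular oxa-Michael addition (6-endo), in which quinidine acts as general base and hydrogen-bond donor and delivers the phenol oxygen to one enone face to set C-2 as (S), after which the kinetic cis-(2S,3R) product 12 is epimerised at C-3 through the enolate to the diequatorial trans-(2S,3S) isomer (about 9:1 expected, residual cis recycled).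

Step 7
Reactants: 13 methyl (S)-3-[(2S,3S)-5,7-dimethoxy-2,3-dimethyl-4-oxochroman-8-yl]hexanoate
Product: 14 (2S,3S,10S)-5-hydroxy-2,3-dimethyl-10-propyl-2,3,9,10-tetrahydro-4H,8H-pyrano[2,3-f]chromene-4,8-dione (the chromanone whose 7-oxygen and side-chain carboxyl are closed to a dihydrocoumarin lactone)
Conditions: BBr3 (6 equiv), CH2Cl2, −78 °C → rt; then 1 M HCl, THF, rt
Reagents that add atoms: none
Why: BBr3 ether cleavage (O–B complexation then bromide SN2 at methyl) frees both phenols, and the 7-OH closes on the side-chain ester during the acidic work-up (lactonisation) to one stable compound, with no stereocentre touched.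

Step 8
Reactants: 14 tricyclic lactone (as in step 7); 15 prenyl bromide (1-bromo-3-methylbut-2-ene)
Product: 17 methyl (S)-3-[(2S,3S)-5,7-dihydroxy-2,3-dimethyl-6-(3-methylbut-2-en-1-yl)-4-oxochroman-8-yl]hexanoate, via des-prenyl dihydroxy ester 16 (not isolated)
Conditions: NaOMe (3 equiv), MeOH, 0 °C, 30 min; then 15 (1.3 equiv), 0 °C → rt; aq. NH4Cl
Reagents that add atoms: sodium methoxide, [Na+].[O-]C
Why: Methoxide transesterification opens the aryl lactone to the methyl ester and the phenoxide of 16, and C-alkylation of this phloroglucinol-type phenoxide (favoured over O-alkylation in the protic solvent) by prenyl bromide puts the prenyl group on C-6, the only unsubstituted ring carbon, while the stereocentres are untouched and any C-3 epimer returns to the trans form.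

**Compound list**
1 | resorcinol (benzene-1,3-diol) | Oc1cccc(O)c1 | starting material
2 | 1,3-dimethoxybenzene | COc1cccc(OC)c1 | intermediate
3 | (E)-hex-2-enoic acid | CCC/C=C/C(=O)O | starting material
4 | trimethylsilyl (E)-hex-2-enoate | CCC/C=C/C(=O)O[Si](C)(C)C | intermediate
5 | trimethylsilyl (S)-3-(2,4-dimethoxyphenyl)hexanoate | CCC[C@@H](CC(=O)O[Si](C)(C)C)c1ccc(OC)cc1OC | intermediate
6 | (S)-3-(2,4-dimethoxyphenyl)hexanoic acid | CCC[C@@H](CC(=O)O)c1ccc(OC)cc1OC | intermediate
7 | (S)-4,6-dimethoxy-3-propylindan-1-one | CCC[C@H]1CC(=O)c2cc(OC)cc(OC)c21 | intermediate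
8 | (S)-5,7-dimethoxy-4-propylchroman-2-one | CCC[C@H]1CC(=O)Oc2cc(OC)cc(OC)c21 | intermediate
9 | methyl (S)-3-(2-hydroxy-4,6-dimethoxyphenyl)hexanoate | CCC[C@@H](CC(=O)OC)c1c(O)cc(OC)cc1OC | intermediate
10 | tigloyl chloride, (E)-2-methylbut-2-enoyl chloride | C/C=C(\C)C(=O)Cl | starting material
11 | methyl (S)-3-{2-hydroxy-4,6-dimethoxy-3-[(E)-2-methylbut-2-enoyl]phenyl}hexanoate | CCC[C@@H](CC(=O)OC)c1c(O)c(C(=O)/C(C)=C/C)c(OC)cc1OC | intermediate
12 | methyl (S)-3-[(2S,3R)-5,7-dimethoxy-2,3-dimethyl-4-oxochroman-8-yl]hexanoate (cis) | CCC[C@@H](CC(=O)OC)c1c(OC)cc(OC)c2c1O[C@@H](C)[C@@H](C)C2=O | intermediate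
13 | methyl (S)-3-[(2S,3S)-5,7-dimethoxy-2,3-dimethyl-4-oxochroman-8-yl]hexanoate (trans) | CCC[C@@H](CC(=O)OC)c1c(OC)cc(OC)c2c1O[C@@H](C)[C@H](C)C2=O | intermediate
14 | (2S,3S,10S)-5-hydroxy-2,3-dimethyl-10-propyl-2,3,9,10-tetrahydro-4H,8H-pyrano[2,3-f]chromene-4,8-dione | CCC[C@H]1CC(=O)Oc2cc(O)c3C(=O)[C@@H](C)[C@H](C)Oc3c21 | intermediate
15 | prenyl bromide, 1-bromo-3-methylbut-2-ene | CC(C)=CCBr | starting material
16 | methyl (S)-3-[(2S,3S)-5,7-dihydroxy-2,3-dimethyl-4-oxochroman-8-yl]hexanoate | CCC[C@@H](CC(=O)OC)c1c(O)cc(O)c2c1O[C@@H](C)[C@H](C)C2=O | intermediate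
17 | methyl (S)-3-[(2S,3S)-5,7-dihydroxy-2,3-dimethyl-6-(3-methylbut-2-en-1-yl)-4-oxochroman-8-yl]hexanoate | CCC[C@@H](CC(=O)OC)c1c(O)c(CC=C(C)C)c(O)c2c1O[C@@H](C)[C@H](C)C2=O | target

**Totals and risks**
Total step count: 8. Longest linear sequence: 8 steps (1 → 17).

Steps most likely to fail:

Step 2 (the new reaction). The arene may be too weak a nucleophile for the silylium-activated enoate, or the enantioselectivity may be low. The fallback uses known chemistry, sets out from 2 and comes back at 6. Compound 2 and hex-2-ynoic acid are joined by Pd(OAc)2-catalysed hydroarylation in CF3CO2H/CH2Cl2 (anti addition of Ar–H across the alkyne) to give (Z)-3-(2,4-dimethoxyphenyl)hex-2-enoic acid F1. F1 is then hydrogenated with Ru(OAc)2[(R)-BINAP] (or its antipode, whichever gives the S acid) under H2 in MeOH to 6.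

Step 6. The bulky ortho side chain with its own stereocentre may erode or override the catalyst control at C-2. The fallback sets out from 9 and comes back at 13, replacing the oxa-Michael closure by an aldol/Mitsunobu closure. TiCl4 and propanoyl chloride give methyl (S)-3-(2-hydroxy-4,6-dimethoxy-3-propanoylphenyl)hexanoate F2. Its boron enolate (the Ipc2BOTf enantiomer that gives the 2S,3R-syn product, i-Pr2NEt, one extra equivalent to mask the phenol) adds to acetaldehyde to give methyl (S)-3-{2-hydroxy-3-[(2S,3R)-3-hydroxy-2-methylbutanoyl]-4,6-dimethoxyphenyl}hexanoate F3. Mitsunobu ring closure of F3 (PPh3, DIAD, THF) with inversion at the carbinol carbon gives the trans-(2S,3S)-chromanone 13.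

Step 8. O-prenylation, over-alkylation or base-induced opening of the chromanone may cut the yield of the direct C-prenylation. The fallback sets out from 14 and comes back at 17, and fixes the position by an ether rearrangement. The 5-OH of 14 is alkylated with 3-chloro-3-methylbut-1-yne (K2CO3, KI, CuI cat., acetone) to (2S,3S,10S)-2,3-dimethyl-5-[(2-methylbut-3-yn-2-yl)oxy]-10-propyl-2,3,9,10-tetrahydro-4H,8H-pyrano[2,3-f]chromene-4,8-dione F4. Semihydrogenation (Pd/CaCO3 poisoned with Pb(OAc)2, quinoline, H2) gives the corresponding 5-[(2-methylbut-3-en-2-yl)oxy] ether F5. Aromatic Claisen rearrangement of F5 (PhMe, 110 °C) moves the allyl unit to C-6, the only free ortho carbon, to give (2S,3S,10S)-5-hydroxy-2,3-dimethyl-6-(3-methylbut-2-en-1-yl)-10-propyl-2,3,9,10-tetrahydro-4H,8H-pyrano[2,3-f]chromene-4,8-dione F6. NaOMe in MeOH at 0 °C then opens the lactone of F6 to 17.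

Further compounds
F1 | step 2 | (Z)-3-(2,4-dimethoxyphenyl)hex-2-enoic acid | CCC/C(=C/C(=O)O)c1ccc(OC)cc1OC
F2 | step 6 | methyl (S)-3-(2-hydroxy-4,6-dimethoxy-3-propanoylphenyl)hexanoate | CCC[C@@H](CC(=O)OC)c1c(O)c(C(=O)CC)c(OC)cc1OC
F3 | step 6 | methyl (S)-3-{2-hydroxy-3-[(2S,3R)-3-hydroxy-2-methylbutanoyl]-4,6-dimethoxyphenyl}hexanoate | CCC[C@@H](CC(=O)OC)c1c(O)c(C(=O)[C@@H](C)[C@@H](C)O)c(OC)cc1OC
F4 | step 8 | (2S,3S,10S)-2,3-dimethyl-5-[(2-methylbut-3-yn-2-yl)oxy]-10-propyl-2,3,9,10-tetrahydro-4H,8H-pyrano[2,3-f]chromene-4,8-dione | CCC[C@H]1CC(=O)Oc2cc(OC(C)(C)C#C)c3C(=O)[C@@H](C)[C@H](C)Oc3c21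
F5 | step 8 | (2S,3S,10S)-2,3-dimethyl-5-[(2-methylbut-3-en-2-yl)oxy]-10-propyl-2,3,9,10-tetrahydro-4H,8H-pyrano[2,3-f]chromene-4,8-dione | CCC[C@H]1CC(=O)Oc2cc(OC(C)(C)C=C)c3C(=O)[C@@H](C)[C@H](C)Oc3c21
F6 | step 8 | (2S,3S,10S)-5-hydroxy-2,3-dimethyl-6-(3-methylbut-2-en-1-yl)-10-propyl-2,3,9,10-tetrahydro-4H,8H-pyrano[2,3-f]chromene-4,8-dione | CCC[C@H]1CC(=O)Oc2c(CC=C(C)C)c(O)c3C(=O)[C@@H](C)[C@H](C)Oc3c21
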